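The route rests on cutting the 2-pyranone ring at C4–C5 and O1–C2. C2–C3–C4 is a malonyl unit whose central carbon C3 already bears the quaternary C(CH3)2CH=CH2 group, and C5–C6(Ph)–O1 is the enol of acetophenone; this pairing of a symmetric 1,3-bis-electrophile with a C,O-bis-nucleophile is what the key step exploits. One [3+3] cyclocondensation of the substituted malonyl dichloride with acetophenone trimethylsilyl enol ether forms both bonds and gives the 3-tert-alkyl-4-hydroxy-6-phenyl-2-pyranone, so prenylation regiochemistry never arises. The precursor is an acyclic acid dichloride made by copper-catalysed vinyl addition to an isopropylidenemalonate, saponification and chlorination. The O4 ester is attached last as a silyl-protected acid.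

Key step: step 4

Assumption: the four building blocks used as starting materials are purchasable, the hydroxypyranone is handled as its 4-hydroxy-2-pyranone tautomer, and no stereocontrol is planned because neither the target nor any intermediate has a stereocentre or a stereogenic alkene.

Step 1
Reactants: 1 diethyl isopropylidenemalonate; 2 vinylmagnesium bromide
Product: 3 diethyl 2-(2-methylbut-3-en-2-yl)malonate
Conditions: 2 (1.3 equiv), CuI (10 mol%), THF, −20 → 0 °C; then cold 1 M aq. HCl
Reagents that add atoms: none
Why: Copper-catalysed conjugate (1,4-) addition of a Grignard reagent to an alkylidenemalonate, in which the vinylcopper species formed in the flask adds to the β,β-dimethyl carbon of the doubly activated alkene and so sets the quaternary carbon with the vinyl group directly attached.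

Step 2
Reactants: 3 diethyl 2-(2-methylbut-3-en-2-yl)malonate
Product: 4 2-(2-methylbut-3-en-2-yl)malonic acid
Conditions: KOH (5 equiv), EtOH–H2O, reflux; then 0 °C, aq. HCl to pH 1, extraction, evaporation below 30 °C
Reagents that add atoms: potassium hydroxide, [K+].[OH-]
Why: Saponification (base-mediated acyl–oxygen ester hydrolysis) is driven to the thermally stable dicarboxylate by excess KOH despite the neighbouring quaternary carbon, and cold acidification with low-temperature isolation avoids the decarboxylation that substituted malonic acids undergo only on heating.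

Step 3
Reactants: 4 2-(2-methylbut-3-en-2-yl)malonic acid
Product: 5 2-(2-methylbut-3-en-2-yl)malonyl dichloride
Conditions: oxalyl chloride (2.5 equiv), N,N-dimethylformamide (cat.), CH2Cl2, 0 → 20 °C; volatiles removed, used crude
Reagents that add atoms: oxalyl chloride, O=C(Cl)C(=O)Cl
Why: Acid chloride formation through the chloroiminium (Vilsmeier-type) species from oxalyl chloride and N,N-dimethylformamide runs at room temperature with only gaseous by-products, so the diacid is never heated and the unactivated vinyl group is left alone.

Step 4
Reactants: 5 2-(2-methylbut-3-en-2-yl)malonyl dichloride; 6 1-phenyl-1-(trimethylsilyloxy)ethene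
Product: 8 4-hydroxy-3-(2-methylbut-3-en-2-yl)-6-phenyl-2H-pyran-2-one, via diketo acid chloride 7 (not isolated)
Conditions: 6 (1.0 equiv) added dropwise to 5 (1.1 equiv), Et2O, −78 → 20 °C, no base; product extracted into cold aq. Na2CO3, then acidified to pH 3
Reagents that add atoms: none
Why: The nucleophilic CH2 carbon of 6 adds to one acyl chloride carbon of 5 and chlorotrimethylsilane is lost (C5–C4 bond), giving the enolisable diketo acid chloride 7. The enol oxygen of its benzoyl group then attacks the second acyl chloride by addition–elimination in a 6-exo-trig closure (O1–C2 bond), and tautomerisation to the aromatic enol gives 8, the only ring made in the route. The closest known reaction type is the cyclocondensation of malonyl dichlorides with ketone silyl enol ethers to 6-substituted 4-hydroxy-2-pyranones. No stereocentre is created. The selectivity needed is one enol ether per malonyl unit (C- then O-acylation within the same molecule, not acylation of a second enol ether), which should be secured by slow addition of 6 to 5 at low temperature and by the fast intramolecular second acylation; regiochemistry cannot arise because 5 is symmetric about C3. The reverse-prenyl group is already on C3, so no C- versus O-allylation question exists, and its isolated vinyl group should be inert to acyl chlorides and to HCl in ether at these temperatures.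

Step 5
Reactants: 9 3-hydroxy-3-methylbutanoic acid
Product: 11 3-methyl-3-(triethylsilyloxy)butanoic acid, via bis-triethylsilyl derivative 10 (not isolated)
Conditions: Et3SiOTf (2.2 equiv), 2,6-lutidine (3 equiv), CH2Cl2, −78 → 0 °C; then MeOH–H2O, 0 → 20 °C; extraction at pH 4–5
Reagents that add atoms: triethylsilyl trifluoromethanesulfonate, CC[Si](CC)(CC)OS(=O)(=O)C(F)(F)F
Why: Silylation with the silyl triflate (needed for a tertiary alcohol) covers both hydroxyl groups, and the silyl ester of 10, far more labile than the hindered tertiary silyl ether, is solvolysed selectively by aqueous methanol in the same flask.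

Step 6
Reactants: 11 3-methyl-3-(triethylsilyloxy)butanoic acid; 8 4-hydroxy-3-(2-methylbut-3-en-2-yl)-6-phenyl-2H-pyran-2-one
Product: 13 3-(2-methylbut-3-en-2-yl)-2-oxo-6-phenyl-2H-pyran-4-yl 3-methyl-3-(triethylsilyloxy)butanoate, via silyloxy acid chloride 12 (not isolated)
Conditions: 11, 1-chloro-N,N,2-trimethylpropenylamine (1.1 equiv), CH2Cl2, 0 → 20 °C; then 8, Et3N (1.5 equiv), 4-(dimethylamino)pyridine (10 mol%), CH2Cl2, 0 °C
Reagents that add atoms: 1-chloro-N,N,2-trimethylpropenylamine, CC(C)=C(Cl)N(C)C (supplies only the chlorine of intermediate 12)
Why: The α-chloroenamine turns the acid into acid chloride 12 without releasing HCl, so the silyl ether survives, and O-acylation of the acidic 4-enol by nucleophilic catalysis follows, with C3 fully substituted so that no C-acylation can compete and reversible acyl transfer expected to funnel any 2-O-acyl isomer to the conjugated 4-acyloxy-2-pyranone.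

Step 7
Reactants: 13 3-(2-methylbut-3-en-2-yl)-2-oxo-6-phenyl-2H-pyran-4-yl 3-methyl-3-(triethylsilyloxy)butanoate
Product: 14 3-(2-methylbut-3-en-2-yl)-2-oxo-6-phenyl-2H-pyran-4-yl 3-hydroxy-3-methylbutanoate (CNP0160044.0)
Conditions: HF·pyridine, extra pyridine, THF, 0 °C; pH 7 phosphate buffer work-up
Reagents that add atoms: none
Why: Fluoride-mediated silyl ether cleavage, driven by Si–F bond formation, is run in a pyridine-buffered, weakly acidic medium so that no alkoxide forms, which should protect the activated enol ester from hydrolysis and from intramolecular attack by the freed tertiary oxygen.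

Compound list
1 | diethyl isopropylidenemalonate | CCOC(=O)C(=C(C)C)C(=O)OCC | starting material
2 | vinylmagnesium bromide | C=C[Mg]Br | starting material
3 | diethyl 2-(2-methylbut-3-en-2-yl)malonate | C=CC(C)(C)C(C(=O)OCC)C(=O)OCC | intermediate
4 | 2-(2-methylbut-3-en-2-yl)malonic acid | C=CC(C)(C)C(C(=O)O)C(=O)O | intermediate
5 | 2-(2-methylbut-3-en-2-yl)malonyl dichloride | C=CC(C)(C)C(C(=O)Cl)C(=O)Cl | intermediate
6 | 1-phenyl-1-(trimethylsilyloxy)ethene (acetophenone trimethylsilyl enol ether) | C=C(O[Si](C)(C)C)c1ccccc1 | starting material
7 | 2-(2-methylbut-3-en-2-yl)-3,5-dioxo-5-phenylpentanoyl chloride (diketo acid chloride) | C=CC(C)(C)C(C(=O)Cl)C(=O)CC(=O)c1ccccc1 | intermediate (not isolated)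
8 | 4-hydroxy-3-(2-methylbut-3-en-2-yl)-6-phenyl-2H-pyran-2-one | C=CC(C)(C)c1c(O)cc(-c2ccccc2)oc1=O | intermediate
9 | 3-hydroxy-3-methylbutanoic acid | CC(C)(O)CC(=O)O | starting material
10 | triethylsilyl 3-methyl-3-(triethylsilyloxy)butanoate (bis-triethylsilyl derivative) | CC[Si](CC)(CC)OC(=O)CC(C)(C)O[Si](CC)(CC)CC | intermediate (not isolated)
11 | 3-methyl-3-(triethylsilyloxy)butanoic acid | CC(C)(CC(=O)O)O[Si](CC)(CC)CC | intermediate
12 | 3-methyl-3-(triethylsilyloxy)butanoyl chloride (silyloxy acid chloride) | CC(C)(CC(=O)Cl)O[Si](CC)(CC)CC | intermediate (not isolated)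
13 | 3-(2-methylbut-3-en-2-yl)-2-oxo-6-phenyl-2H-pyran-4-yl 3-methyl-3-(triethylsilyloxy)butanoate | C=CC(C)(C)c1c(OC(=O)CC(C)(C)O[Si](CC)(CC)CC)cc(-c2ccccc2)oc1=O | intermediate
14 | 3-(2-methylbut-3-en-2-yl)-2-oxo-6-phenyl-2H-pyran-4-yl 3-hydroxy-3-methylbutanoate (CNP0160044.0) | C=CC(C)(C)c1c(OC(=O)CC(C)(C)O)cc(-c2ccccc2)oc1=O | target

Total step count: 7.
Longest linear sequence: 6 steps (steps 1, 2, 3, 4, 6, 7); step 5 is a one-step side branch.

Steps most likely to fail

1. Step 4. The first acylation next to the quaternary carbon may be slow. A second enol ether could then acylate the same malonyl unit before ring closure, or the HCl released could desilylate the enol ether before it reacts. The fallback keeps the pyranone annulation but moves the creation of the quaternary carbon to a later, intramolecular step. It sets out from 6 and returns at 8. Compound 6 is condensed with unsubstituted malonyl dichloride under the same conditions to give 4-hydroxy-6-phenyl-2H-pyran-2-one F1. Mitsunobu O-alkylation with 3-methylbut-2-en-1-ol (PPh3, diisopropyl azodicarboxylate, THF) gives 4-[(3-methylbut-2-en-1-yl)oxy]-6-phenyl-2H-pyran-2-one F2. A [3,3] Claisen rearrangement in refluxing acetic anhydride with NaOAc then transfers the allyl unit with inversion to C3, the only position joined to O4 through a ring double bond. The enol is trapped in the same flask as 3-(2-methylbut-3-en-2-yl)-2-oxo-6-phenyl-2H-pyran-4-yl acetate F3, which blocks cyclisation of the enol onto the vinyl group. Brief methanolysis (K2CO3, MeOH, 0 °C, then acidification) releases 8.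

2. Step 6. Acyl transfer to O4, which is shielded by the neighbouring tert-alkyl group, may be slow. The amine base could then consume the acid chloride through ketene formation and dimerisation, or through β-elimination of silanol. The fallback drops the protecting group and the acid chloride. It sets out from 8 (with purchased 9) and returns at 14. Steglich-type esterification of 8 with unprotected 9 (N-(3-dimethylaminopropyl)-N'-ethylcarbodiimide hydrochloride, catalytic 4-(dimethylamino)pyridine, CH2Cl2, 0 °C) should acylate only the acidic enol, since the tertiary hydroxyl is too hindered to compete. It gives the target directly, so steps 5 and 7 are not needed; it makes no compound outside the list (F0).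

3. Step 7. Fluoride or pyridine may attack the activated enol ester carbonyl and strip the acyl group before the hindered tertiary silyl ether is fully cleaved. The fallback replaces the fluoride step by a silyl group that leaves hydrolytically during work-up. It sets out from 9 and returns at 14. Compound 9 is bis-silylated (chlorotrimethylsilane, Et3N, CH2Cl2) to trimethylsilyl 3-methyl-3-(trimethylsilyloxy)butanoate F4. Its silyl ester is converted directly and under neutral conditions (oxalyl chloride, catalytic N,N-dimethylformamide, CH2Cl2, 0 °C) into 3-methyl-3-(trimethylsilyloxy)butanoyl chloride F5. Acylation of 8 as in step 6 gives 3-(2-methylbut-3-en-2-yl)-2-oxo-6-phenyl-2H-pyran-4-yl 3-methyl-3-(trimethylsilyloxy)butanoate F6. The trimethylsilyl ether is then hydrolysed by a short treatment with cold dilute aqueous citric acid in THF, giving 14 without fluoride.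

Further compounds
F1 | step 4 | 4-hydroxy-6-phenyl-2H-pyran-2-one | O=c1cc(O)cc(-c2ccccc2)o1
F2 | step 4 | 4-[(3-methylbut-2-en-1-yl)oxy]-6-phenyl-2H-pyran-2-one | CC(C)=CCOc1cc(-c2ccccc2)oc(=O)c1
F3 | step 4 | 3-(2-methylbut-3-en-2-yl)-2-oxo-6-phenyl-2H-pyran-4-yl acetate | C=CC(C)(C)c1c(OC(C)=O)cc(-c2ccccc2)oc1=O
F0 | step 6 | none | none
F4 | step 7 | trimethylsilyl 3-methyl-3-(trimethylsilyloxy)butanoate | CC(C)(CC(=O)O[Si](C)(C)C)O[Si](C)(C)C
F5 | step 7 | 3-methyl-3-(trimethylsilyloxy)butanoyl chloride | CC(C)(CC(=O)Cl)O[Si](C)(C)C
F6 | step 7 | 3-(2-methylbut-3-en-2-yl)-2-oxo-6-phenyl-2H-pyran-4-yl 3-methyl-3-(trimethylsilyloxy)butanoate | C=CC(C)(C)c1c(OC(=O)CC(C)(C)O[Si](C)(C)C)cc(-c2ccccc2)oc1=O
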